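## Retrosynthetic overview

1. Target 20 ⇐ Shi epoxidation of the prenyl alkene (ring C, the C10–C11 oxirane) of tris-angelate 19 ⇐ angeloylation at O2 of epoxy alcohol 17 ⇐ hydroxyl-directed epoxidation (ring B, the C3–C4 oxirane) and Luche reduction of bis-angelate enone 15.
2. 15 ⇐ double angeloylation of diol 12 ⇐ trans α′-hydroxylation of carvone-type enone 11 ⇐ cross-metathesis (allyl to prenyl) of carbinol 9.
3. 9 ⇐ chiral-phosphoric-acid allylboration (C8–C9 bond, sets C8) of 2-substituted acrolein 7 ⇐ organocatalytic α-methylenation of aldehyde 5.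
4. 5 ⇐ key step: amine-catalysed aldol condensation that selects between the two enantiotopic CH2CHO arms of prochiral keto-dialdehyde 4 (forms ring A, sets C6) ⇐ ozonolysis of cyclopentene ketone 3 ⇐ acid 1 + ethyllithium 2.
5. Ring order: ring A (cyclohexenone, step 2), then ring B (step 9), then ring C (step 11).

Conventions: Ang = angeloyl = (Z)-2-methylbut-2-enoyl. Ring A is numbered C1 (OAng), C2 (OAng), C3 (CH3, oxirane), C4 (oxirane), C5 (CH2), C6 (side chain); the side chain is C7 (=CH2), C8 (OAng), C9, C10, C11. β is the face of the C6 side chain.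

Assumption: 2-(cyclopent-3-en-1-yl)acetic acid (1) and angelic anhydride (18) are taken as catalogue chemicals.

## Route

Step 1
Reactants: 1 2-(cyclopent-3-en-1-yl)acetic acid; 2 ethyllithium
Product: 3 1-(cyclopent-3-en-1-yl)butan-2-one
Conditions: EtLi (2.2 equiv), Et2O, −78 → 0 °C; then cold 1 M HCl
Reagents that add atoms: ethyllithium (2), [Li]CC
Why: Organolithium addition to a lithium carboxylate (acid-to-ketone synthesis), in which the second equivalent gives a gem-dilithium alkoxide that cannot collapse before the quench, so the ketone is not over-alkylated; no stereocentre is formed.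

Step 2
Reactants: 3 1-(cyclopent-3-en-1-yl)butan-2-one
Product: 5 (S)-2-(4-methyl-5-oxocyclohex-3-en-1-yl)acetaldehyde, via keto-dialdehyde 4 (not isolated)
Conditions: O3, CH2Cl2, −78 °C; PPh3; then toluene, 9-amino-9-deoxy-epi-quinine or 9-amino-9-deoxy-epi-quinidine (10 mol %, pseudo-enantiomer giving 5), AcOH (30 mol %), −20 °C → rt
Reagents that add atoms: ozone, [O-][O+]=O
Why: Proposed new method: ozonolysis (known) gives the prochiral keto-dialdehyde 4, whose only feasible intramolecular aldol closures are the two mirror-image six-membered attacks of the ethyl-ketone α-carbon on one or the other CH2CHO arm (every other combination would be four-membered), so a primary-amine catalyst that forms the Z-enamine on the ethyl side and hydrogen-bonds one aldehyde through its protonated quinuclidine in a chair-like 6-enolendo transition state should select one enantiotopic arm, set C6 (S) and, after irreversible dehydration, close ring A; the closest known reaction types are the Hajos–Parrish cyclisation and the cinchona-primary-amine desymmetrising aldol condensation of 4-substituted heptane-2,6-diones, whereas selection between two enantiotopic aldehyde acceptors has not been shown, so the sense of induction must be assigned experimentally and the pseudo-enantiomer that furnishes the S aldehyde is the one used.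

Step 3
Reactants: 5 (S)-2-(4-methyl-5-oxocyclohex-3-en-1-yl)acetaldehyde; 6 formaldehyde
Product: 7 (R)-2-(4-methyl-5-oxocyclohex-3-en-1-yl)prop-2-enal
Conditions: 37% aq. HCHO, pyrrolidine (10 mol %), EtCO2H (10 mol %), i-PrOH, 45 °C
Reagents that add atoms: formaldehyde (6), C=O
Why: Organocatalytic Mannich-type α-methylenation of an aldehyde (enamine adds to formaldehyde-derived iminium, then the amine is eliminated), selective for the aldehyde over the ketone; C6 keeps its geometry and only its CIP letter changes.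

Step 4
Reactants: 7 (R)-2-(4-methyl-5-oxocyclohex-3-en-1-yl)prop-2-enal; 8 allylboronic acid pinacol ester
Product: 9 (5R)-5-[(3S)-3-hydroxyhexa-1,5-dien-2-yl]-2-methylcyclohex-2-en-1-one
Conditions: (S)-TRIP [(S)-3,3′-bis(2,4,6-triisopropylphenyl)-1,1′-binaphthyl-2,2′-diyl hydrogen phosphate] (5 mol %), 4 Å MS, toluene, −30 °C; aq. work-up
Reagents that add atoms: allylboronic acid pinacol ester (8), C=CCB1OC(C)(C)C(C)(C)O1
Why: Chiral-phosphoric-acid-catalysed allylboration of an aldehyde through a closed chair transition state with the acid hydrogen-bonded to the boronate oxygen, in which the catalyst rather than the remote C6 centre chooses the aldehyde face; the (S)-acid is the antipode of the one that gives (R)-carbinols from aryl and alkenyl aldehydes, so it should give 8S, and the enone carbonyl is too unreactive to compete.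

Step 5
Reactants: 9 (5R)-5-[(3S)-3-hydroxyhexa-1,5-dien-2-yl]-2-methylcyclohex-2-en-1-one; 10 2-methylbut-2-ene
Product: 11 (5R)-5-[(3S)-3-hydroxy-6-methylhepta-1,5-dien-2-yl]-2-methylcyclohex-2-en-1-one
Conditions: second-generation Grubbs catalyst [RuCl2(=CHPh)(PCy3)(H2IMes)] (3 mol %), 2-methylbut-2-ene/CH2Cl2, 35 °C
Reagents that add atoms: 2-methylbut-2-ene (10), CC=C(C)C
Why: Olefin cross-metathesis in which only the monosubstituted terminal alkene enters the cycle and is capped by excess 2-methylbut-2-ene as the prenyl alkene, while the 1,1-disubstituted and enone alkenes are inert and no stereocentre is touched.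

Step 6
Reactants: 11 (5R)-5-[(3S)-3-hydroxy-6-methylhepta-1,5-dien-2-yl]-2-methylcyclohex-2-en-1-one
Product: 12 (5S,6S)-6-hydroxy-5-[(3S)-3-hydroxy-6-methylhepta-1,5-dien-2-yl]-2-methylcyclohex-2-en-1-one
Conditions: NaN(SiMe3)2 (2.3 equiv), THF, −78 °C; 2-(phenylsulfonyl)-3-phenyloxaziridine (1.3 equiv), −78 °C; H2O
Reagents that add atoms: 2-(phenylsulfonyl)-3-phenyloxaziridine, O=S(=O)(c1ccccc1)N1OC1c1ccccc1
Why: Davis oxaziridine hydroxylation of the kinetic cross-conjugated (α′) sodium enolate formed beside the C8 alkoxide, with the oxidant approaching C1 anti to the adjacent C6 substituent to give the trans (1α) hydroxyl, which is also the thermodynamic epimer.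

Step 7
Reactants: 12 (5S,6S)-6-hydroxy-5-[(3S)-3-hydroxy-6-methylhepta-1,5-dien-2-yl]-2-methylcyclohex-2-en-1-one; 13 angelic acid
Product: 15 (1S,6S)-3-methyl-2-oxo-6-[(3S)-3-(angeloyloxy)-6-methylhepta-1,5-dien-2-yl]cyclohex-3-en-1-yl angelate, via mixed anhydride 14 (not isolated)
Conditions: 13 (3 equiv), 2,4,6-Cl3C6H2COCl (3 equiv), Et3N (3 equiv), toluene, rt, filter; then 12, toluene, 75 °C (no DMAP)
Reagents that add atoms: angelic acid (13), C/C=C(/C)C(=O)O
Why: Yamaguchi-type esterification through the 2,4,6-trichlorobenzoyl mixed anhydride, run thermally without a nucleophilic amine so that both secondary hydroxyls are acylated without Z-to-E isomerisation of angelate to tiglate; C1 and C8 are retained.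

Step 8
Reactants: 15 (1S,6S)-3-methyl-2-oxo-6-[(3S)-3-(angeloyloxy)-6-methylhepta-1,5-dien-2-yl]cyclohex-3-en-1-yl angelate
Product: 16 (1S,2S,6S)-2-hydroxy-3-methyl-6-[(3S)-3-(angeloyloxy)-6-methylhepta-1,5-dien-2-yl]cyclohex-3-en-1-yl angelate
Conditions: NaBH4, CeCl3·7H2O, MeOH, −78 °C; cold AcOH quench
Reagents that add atoms: none
Why: Luche 1,2-reduction in which the small hydride attacks the enone carbonyl axially on the half-chair that holds the C1 ester and C6 side chain equatorial, giving the equatorial 2β-alcohol (trans to O1, cis to the side chain, as in carvone to cis-carveol) and leaving esters and alkenes alone.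

Step 9
Reactants: 16 (1S,2S,6S)-2-hydroxy-3-methyl-6-[(3S)-3-(angeloyloxy)-6-methylhepta-1,5-dien-2-yl]cyclohex-3-en-1-yl angelate
Product: 17 (1S,2R,3R,4S,6S)-3,4-epoxy-2-hydroxy-3-methyl-6-[(3S)-3-(angeloyloxy)-6-methylhepta-1,5-dien-2-yl]cyclohexyl angelate (oxirane cis to the 2-hydroxyl)
Conditions: VO(acac)2 (5 mol %), t-BuOOH (1.5 equiv), CH2Cl2, 0 °C → rt
Reagents that add atoms: tert-butyl hydroperoxide, CC(C)(C)OO
Why: Hydroxyl-directed epoxidation in which the vanadium alkylperoxide bound to the only free hydroxyl (O2) delivers oxygen to the adjacent ring alkene on the β face, setting C3 and C4, while the undirected prenyl, 1,1-disubstituted and angelate alkenes react far more slowly.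

Step 10
Reactants: 17 (1S,2R,3R,4S,6S)-3,4-epoxy-2-hydroxy-3-methyl-6-[(3S)-3-(angeloyloxy)-6-methylhepta-1,5-dien-2-yl]cyclohexyl angelate; 18 angelic anhydride
Product: 19 (1S,2R,3S,4S,6S)-3,4-epoxy-3-methyl-6-[(3S)-3-(angeloyloxy)-6-methylhepta-1,5-dien-2-yl]cyclohexane-1,2-diyl diangelate
Conditions: LiN(SiMe3)2 (1.1 equiv), THF, −78 °C; 18 (1.5 equiv), −78 → 0 °C; H2O
Reagents that add atoms: angelic anhydride (18), C/C=C(/C)C(=O)OC(=O)/C(C)=C\C
Why: Acylation of the lithium alkoxide with angelic anhydride, a non-acidic method without nucleophilic catalyst that keeps the Z-geometry and the oxirane; a 1,2-acyl shift between O1 and O2 would be degenerate and the cis epoxy-alkoxide cannot undergo Payne rearrangement.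

Step 11
Reactants: 19 (1S,2R,3S,4S,6S)-3,4-epoxy-3-methyl-6-[(3S)-3-(angeloyloxy)-6-methylhepta-1,5-dien-2-yl]cyclohexane-1,2-diyl diangelate
Product: 20 (1S,2R,3S,4S,6S)-3,4-epoxy-3-methyl-6-{(3S)-3-(angeloyloxy)-4-[(2R)-3,3-dimethyloxiran-2-yl]but-1-en-2-yl}cyclohexane-1,2-diyl diangelate (CNP0258231.3)
Conditions: D-fructose-derived Shi ketone (30 mol %), Oxone (2KHSO5·KHSO4·K2SO4), K2CO3, Bu4NHSO4, MeCN/CH2(OMe)2–aq. Na2B4O7 buffer (pH 10.5), 0 °C
Reagents that add atoms: potassium peroxymonosulfate (active part of Oxone), [K+].[O-]S(=O)(=O)OO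
Why: Shi asymmetric epoxidation (chiral dioxirane, spiro transition state) is catalyst-controlled and, by the model that gives (R,R)-oxiranes from trans and trisubstituted alkenes, should give the 10R oxirane on the electron-rich prenyl alkene, while the electron-poor angelates and the hindered, inductively deactivated 1,1-disubstituted alkene are left.

## Compound list

1 | 2-(cyclopent-3-en-1-yl)acetic acid | OC(=O)CC1CC=CC1 | starting material
2 | ethyllithium | [Li]CC | starting material
3 | 1-(cyclopent-3-en-1-yl)butan-2-one | CCC(=O)CC1CC=CC1 | intermediate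
4 | 3-(2-oxobutyl)pentanedial (prochiral keto-dialdehyde) | CCC(=O)CC(CC=O)CC=O | intermediate
5 | (S)-2-(4-methyl-5-oxocyclohex-3-en-1-yl)acetaldehyde | O=CC[C@@H]1CC=C(C)C(=O)C1 | intermediate
6 | formaldehyde | C=O | starting material
7 | (R)-2-(4-methyl-5-oxocyclohex-3-en-1-yl)prop-2-enal | C=C(C=O)[C@@H]1CC=C(C)C(=O)C1 | intermediate
8 | allylboronic acid pinacol ester | C=CCB1OC(C)(C)C(C)(C)O1 | starting material
9 | (5R)-5-[(3S)-3-hydroxyhexa-1,5-dien-2-yl]-2-methylcyclohex-2-en-1-one | C=C([C@H](CC=C)O)[C@@H]1CC=C(C)C(=O)C1 | intermediate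
10 | 2-methylbut-2-ene | CC=C(C)C | starting material
11 | (5R)-5-[(3S)-3-hydroxy-6-methylhepta-1,5-dien-2-yl]-2-methylcyclohex-2-en-1-one | C=C([C@H](CC=C(C)C)O)[C@@H]1CC=C(C)C(=O)C1 | intermediate
12 | (5S,6S)-6-hydroxy-5-[(3S)-3-hydroxy-6-methylhepta-1,5-dien-2-yl]-2-methylcyclohex-2-en-1-one | C=C([C@H](CC=C(C)C)O)[C@@H]1CC=C(C)C(=O)[C@H]1O | intermediate
13 | angelic acid, (Z)-2-methylbut-2-enoic acid | C/C=C(/C)C(=O)O | starting material
14 | angelic 2,4,6-trichlorobenzoic anhydride (mixed anhydride) | C/C=C(/C)C(=O)OC(=O)c1c(Cl)cc(Cl)cc1Cl | intermediate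
15 | (1S,6S)-3-methyl-2-oxo-6-[(3S)-3-(angeloyloxy)-6-methylhepta-1,5-dien-2-yl]cyclohex-3-en-1-yl angelate | C=C([C@H](CC=C(C)C)OC(=O)/C(C)=C\C)[C@@H]1CC=C(C)C(=O)[C@H]1OC(=O)/C(C)=C\C | intermediate
16 | (1S,2S,6S)-2-hydroxy-3-methyl-6-[(3S)-3-(angeloyloxy)-6-methylhepta-1,5-dien-2-yl]cyclohex-3-en-1-yl angelate | C=C([C@H](CC=C(C)C)OC(=O)/C(C)=C\C)[C@@H]1CC=C(C)[C@H](O)[C@H]1OC(=O)/C(C)=C\C | intermediate
17 | (1S,2R,3R,4S,6S)-3,4-epoxy-2-hydroxy-3-methyl-6-[(3S)-3-(angeloyloxy)-6-methylhepta-1,5-dien-2-yl]cyclohexyl angelate | C=C([C@H](CC=C(C)C)OC(=O)/C(C)=C\C)[C@@H]1C[C@@H]2O[C@]2(C)[C@H](O)[C@H]1OC(=O)/C(C)=C\C | intermediate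
18 | angelic anhydride, (Z)-2-methylbut-2-enoic anhydride | C/C=C(/C)C(=O)OC(=O)/C(C)=C\C | starting material
19 | (1S,2R,3S,4S,6S)-3,4-epoxy-3-methyl-6-[(3S)-3-(angeloyloxy)-6-methylhepta-1,5-dien-2-yl]cyclohexane-1,2-diyl diangelate | C=C([C@H](CC=C(C)C)OC(=O)/C(C)=C\C)[C@@H]1C[C@@H]2O[C@]2(C)[C@H](OC(=O)/C(C)=C\C)[C@H]1OC(=O)/C(C)=C\C | intermediate
20 | (1S,2R,3S,4S,6S)-3,4-epoxy-3-methyl-6-{(3S)-3-(angeloyloxy)-4-[(2R)-3,3-dimethyloxiran-2-yl]but-1-en-2-yl}cyclohexane-1,2-diyl diangelate | C=C([C@H](C[C@H]1OC1(C)C)OC(=O)/C(C)=C\C)[C@@H]1C[C@@H]2O[C@]2(C)[C@H](OC(=O)/C(C)=C\C)[C@H]1OC(=O)/C(C)=C\C | target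

## Step count and risks

Total steps: 11. Longest linear sequence: 11 (fully linear; 2, 6, 8, 10, 13 and 18 are purchased).

Steps most likely to fail:

**Step 2 (proposed new desymmetrising aldol condensation).** The risk is low enantioselection between the two aldehyde arms, or consumption of the dialdehyde by the amine. The fallback sets out from 4 and comes back at 9, using known chemistry only. Compound 4 is cyclised without enantiocontrol by an ordinary acid- or ammonium-salt-catalysed intramolecular aldol condensation (TsOH or piperidinium acetate, toluene) to racemic 2-(4-methyl-5-oxocyclohex-3-en-1-yl)acetaldehyde F1. This is methylenated as in step 3 to racemic 2-(4-methyl-5-oxocyclohex-3-en-1-yl)prop-2-enal F2. The catalyst-controlled allylboration of step 4 then sets the first enantioenriched centre (C8) and turns the racemate into two 8S diastereomers: compound 9 and its C6 epimer (5S)-5-[(3S)-3-hydroxyhexa-1,5-dien-2-yl]-2-methylcyclohex-2-en-1-one F3. Chromatographic separation (preparative HPLC if needed) returns 9, at most half of the material, to step 5.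

**Step 6 (α′-hydroxylation of a dianion).** The risks are a poor trans:cis ratio at C1 and addition of the enolate to the sulfonimine by-product. The fallback sets out from 9 and comes back at 12; it moves the oxygenation ahead of the metathesis and switches to a Rubottom oxidation. Compound 9 is treated with LiN(iPr)2 (2.2 equiv) and Me3SiCl in THF at −78 °C to give the bis-trimethylsilyl derivative of 9 (8-O-trimethylsilyl ether, ring as the 2-trimethylsilyloxy-3-methylcyclohexa-1,3-diene with C1=C2 and C3=C4) F4. Buffered mCPBA (NaHCO3, CH2Cl2/hexane, −20 °C) attacks only the electron-rich silyloxydiene, anti to the C6 substituent, since the terminal and 1,1-disubstituted alkenes are slow. Citric acid/MeOH then gives (5S,6S)-6-hydroxy-5-[(3S)-3-hydroxyhexa-1,5-dien-2-yl]-2-methylcyclohex-2-en-1-one F5. Cross-metathesis with 10 under the conditions of step 5 gives 12.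

**Step 9 (vanadium-directed epoxidation).** The C2 hydroxyl is pseudo-equatorial, so the reaction may be slow or may oxidise the alcohol back to the enone. The fallback sets out from 15 and comes back at 20; it inverts the order of the two epoxidations and replaces vanadium by hydrogen-bond-directed peracid delivery, which works for pseudo-equatorial cyclohexenols. Shi epoxidation of 15 under the conditions of step 11 (the ring alkene is an unreactive enone at this stage) gives (1S,6S)-3-methyl-2-oxo-6-{(3S)-3-(angeloyloxy)-4-[(2R)-3,3-dimethyloxiran-2-yl]but-1-en-2-yl}cyclohex-3-en-1-yl angelate F6. Luche reduction as in step 8 gives (1S,2S,6S)-2-hydroxy-3-methyl-6-{(3S)-3-(angeloyloxy)-4-[(2R)-3,3-dimethyloxiran-2-yl]but-1-en-2-yl}cyclohex-3-en-1-yl angelate F7. Henbest epoxidation (mCPBA, NaHCO3, CH2Cl2, 0 °C) then gives (1S,2R,3R,4S,6S)-3,4-epoxy-2-hydroxy-3-methyl-6-{(3S)-3-(angeloyloxy)-4-[(2R)-3,3-dimethyloxiran-2-yl]but-1-en-2-yl}cyclohexyl angelate F8, which is acylated with LiN(SiMe3)2 and 18 as in step 10 to give 20.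

Further compounds
F1 | step 2 | racemic 2-(4-methyl-5-oxocyclohex-3-en-1-yl)acetaldehyde | O=CCC1CC=C(C)C(=O)C1
F2 | step 2 | racemic 2-(4-methyl-5-oxocyclohex-3-en-1-yl)prop-2-enal | C=C(C=O)C1CC=C(C)C(=O)C1
F3 | step 2 | (5S)-5-[(3S)-3-hydroxyhexa-1,5-dien-2-yl]-2-methylcyclohex-2-en-1-one | C=C([C@H](CC=C)O)[C@H]1CC=C(C)C(=O)C1
F4 | step 6 | bis-trimethylsilyl derivative of 9 (8-O-trimethylsilyl ether, ring as 2-trimethylsilyloxy-3-methylcyclohexa-1,3-diene) | C=C([C@H](CC=C)O[Si](C)(C)C)[C@@H]1CC=C(C)C(O[Si](C)(C)C)=C1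
F5 | step 6 | (5S,6S)-6-hydroxy-5-[(3S)-3-hydroxyhexa-1,5-dien-2-yl]-2-methylcyclohex-2-en-1-one | C=C([C@H](CC=C)O)[C@@H]1CC=C(C)C(=O)[C@H]1O
F6 | step 9 | (1S,6S)-3-methyl-2-oxo-6-{(3S)-3-(angeloyloxy)-4-[(2R)-3,3-dimethyloxiran-2-yl]but-1-en-2-yl}cyclohex-3-en-1-yl angelate | C=C([C@H](C[C@H]1OC1(C)C)OC(=O)/C(C)=C\C)[C@@H]1CC=C(C)C(=O)[C@H]1OC(=O)/C(C)=C\C
F7 | step 9 | (1S,2S,6S)-2-hydroxy-3-methyl-6-{(3S)-3-(angeloyloxy)-4-[(2R)-3,3-dimethyloxiran-2-yl]but-1-en-2-yl}cyclohex-3-en-1-yl angelate | C=C([C@H](C[C@H]1OC1(C)C)OC(=O)/C(C)=C\C)[C@@H]1CC=C(C)[C@H](O)[C@H]1OC(=O)/C(C)=C\C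
F8 | step 9 | (1S,2R,3R,4S,6S)-3,4-epoxy-2-hydroxy-3-methyl-6-{(3S)-3-(angeloyloxy)-4-[(2R)-3,3-dimethyloxiran-2-yl]but-1-en-2-yl}cyclohexyl angelate | C=C([C@H](C[C@H]1OC1(C)C)OC(=O)/C(C)=C\C)[C@@H]1C[C@@H]2O[C@]2(C)[C@H](O)[C@H]1OC(=O)/C(C)=C\C
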